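The earlier runs and the new flask are calculated for substances that don't exist; the scatter is artificial.

By 8.00 h the green flask, the one asked about, has 26.0% of its charge in neither target nor starting material, and from that gap you can reckon the leak of target at 60 °C.

in all of them: starting material 0.17 M
- green: coupling partner 0.51 M; temperature 60 °C; the very flask that is asked about, followed so far
- teal: coupling partner 0.51 M; temperature 66 °C; run made earlier
- flask: coupling partner 0.510 M; temperature 60 °C; time 8.0 h

| run | time / h | target / % | starting material / % |
|---|---|---|---|
| green | 1.33 | 16 | 82 |
| green | 2.50 | 28 | 67 |
| green | 4.00 | 33 | 61 |
| green | 5.00 | 34 | 56 |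
| green | 6.00 | 34 | 48 |
| green | 8.00 | 32 | 42 |
| teal | 1.33 | 23 | 74 |
| teal | 2.50 | 31 | 61 |
| teal | 4.00 | 28 | 50 |
| teal | 5.00 | 29 | 39 |
| teal | 6.00 | 30 | 40 |
| teal | 8.00 | 29 | 30 |

(readings scatter by 2 percentage points)

- alpha: at 8.0 h raise the temperature by 15 K, then wait 2.5 h
- eta: at 8.0 h add coupling partner, 50.0% of the amount charged, then wait 2.5 h
- beta: change nothing and wait 2.5 h more
- gamma: at 8.0 h take out 90% of the target then present, then wait 2.5 h

- what is taken out of target is counted as made
- steps that have been proposed: starting material + coupling partner <-> target + by-product; target + by-product -> side product
- additions bring no volume worth counting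

1. target, in percent of the starting material first charged, at 8.0 h
2. the option that brings most further target ("none" if no option brings more than 2 percentage points) (alpha / eta / beta / gamma / none)
3. target present, with what was taken out counted in, in percent of the starting material first charged, after alpha
4. target present, with what was taken out counted in, in percent of the starting material first charged, after gamma

Under the proposed steps, target and by-product form together and go together, so c(by-product) equals c(target) and the gap is side product. At 4.00 h the green gap read 6.00%. Divide its growth by the elapsed time and by the squared mean target, as fractions of the charge, and you get the leak constant 0.473 /h, side product formed per hour per unit of c(target)·c(by-product), a second-order rate constant on the scale of the charge.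

I commit to 32% target at 8.0 h. At that level the leak takes 12 percentage points in 2.5 h. The readings from 5.00 h on fall by just 1.7 points in that time, less than the leak, so net making is the difference, 10 points.

Gamma leaves 3.20% target and the by-product untouched. Holding net making, target averages 8.43% and by-product 37.0% of the charge, so the leak takes 3.7 points, less than net making. The gain is 6.7 points, which makes my gamma 38.7%.

The weak link is L, whose gap difference scatters by 4 points. Lower L to 0.379 /h: net making becomes 8 points and the gain 5.6 points, still more than the margin. Teal, at 66 °C, holds less target than green at 8.00 h, so I expect nothing from alpha.

The forecast says 32% now, gamma best, 22% after alpha and 40% after gamma. On alpha, with S the starting material: “S is consumed faster, but loss grows more”.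

The flask gives 31.8%, and gamma is best, at 38.6% with a gain of 6.8 points against my 6.7 points. Alpha ends at 23.5%, waiting changes target by −2.4 points, and eta brings 0.94 points, less than the margin.

    starting material + coupling partner ⇌ target + by-product (K = 0.360, k = 8.00 × 10⁻⁵ /M/s, Ea = 62.0 kJ/mol, ΔH = 20.0 kJ/mol)
    target + by-product → side product (k = 7.10 × 10⁻⁴ /M/s, Ea = 76.0 kJ/mol)
    (constants at 60 °C)

Take the same flask read at 2.0 h, with target at 22.3%. For a straight rise, mean squared target is a third of the final square, so L gives 1.57% side product, and that flask holds 1.70%.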